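The slow thing to watch here is not the target but what goes missing: in the theta run, target plus isomer of the product falls short of the charge, and over the later readings the gap widens.

- theta: starting material 0.050 M; the very flask that is asked about, followed so far
- flask: starting material 0.050 M; time 15 d

- theta (time / d: target / %, isomer of the product / %): 0.333: 50.7, 42.1; 0.833: 50.6, 43.3; 1.67: 52.0, 41.7; 2.50: 54.3, 39.5; 4.00: 55.9, 35.5; 5.00: 58.1, 33.6; 6.00: 58.3, 31.6

(each reading ± 0.3 percentage points)

- share of target in target plus isomer of the product at 15 min
- share of target in target plus isomer of the product at 10 h
- share of target in target plus isomer of the product at 15 d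
- which of target and isomer of the product there is more of at 15 d

- the earlier runs were read with a standard deviation of 0.3 percentage points
- a reading or a percentage of target counts all its forms, free or not

At 1.67 d the gap in the theta run reads 6.30 %. From then until 6.00 d it grows, read from these two end points, on average by:

leak = 0.00878 d⁻¹

This leak, the fraction of the charge lost from target plus isomer per day, is treated as an apparent zero order. Is it scatter? The drop of 3.8 percentage points is larger than the 0.6 points of scatter that a difference of two such sums carries. But why constant? The sum might instead lose a fixed step of its logarithm per day:

0.00415 d⁻¹, so the sum at 15 d is 82.5 %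

The constant leak gives 82.0 %, so the two laws part by 0.49 points.

The split is harder. Isomer falling at its own logarithmic pace reaches 17.8 %, which makes the share 78.3 %. Yet that pace reads slower from 4.00 d on than before it, so we lean below this figure. For 15 min the leak says nothing, and we give no number.

For 15 min, 10 h and 15 d the forecast said 54.3 %, 54.5 % and 76 %, with target ahead at the end, and said of the flat early share that it “looks like a kinetic split set during fast formation”.

For the same times the flask gives 69.7 %, 53.9 % and 70.2 %, with target ahead at the end.

    target → over-reaction product (k = 0.0136 h⁻¹)
    starting material ⇌ target (K = 3.17, k = 0.820 h⁻¹)
    crystals ⇌ target, rate k3*(cs3 - [target]) while solid is left; crystals form when [target] > cs3 (solubility = 1.40 mM, k = 0.204 h⁻¹)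
    starting material ⇌ isomer of the product (K = 26.6, k = 0.345 h⁻¹)

In this flask the half-life of dissolved target by the loss to over-reaction product alone, 2.1 d, is short against 15 d, yet at 15.0 d 54.7 % of the 57.4 % of target stands as crystals, and over-reaction product 17.4 % with starting material 0.871 % fills the gap that the leak put at 18.0 %. Taken as a fixed concentration per day, the leak becomes 0.00366 d⁻¹ in the neighbour flask charged with 0.12 M, which with the same early gap gives 11.2 %, and at 15.0 d that neighbour holds 10.7 % of over-reaction product and 0.410 % of starting material.

The numbers in the tables are calculated on assumed constants; scatter was added.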